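**Retrosynthetic overview**

1. Target 17 ⇒ ester C–O bond: palmitoyl chloride 16 + keto diol 15 (only the primary OH is acylated).
2. 15 ⇒ cyclohexenone 13 by hydrogenation (ring C=C saturated, O-benzyl removed).
3. 13 ⇒ acyclic dienone 12 by ring-closing metathesis. With the target ring numbered from the carbinol carbon C1 to the ketone carbon C4, the ring bond C2–C3 joins the CH2 beside the carbinol to the CH2 beside the ketone. It is made as C2=C3 from a vinyl group on C1 and a vinyl ketone at C4, which closes the only ring, the six-membered carbocycle.
4. 12 ⇒ diol 11 (MnO2) ⇒ lactol 9 + vinylmagnesium bromide 6 ⇒ acetal 7 ⇒ ketone 5 + 6 ⇒ Weinreb amide 2 (from ester 1) + Grignard reagent of bromoacetal 3.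

Key step: step 7

Remark on the chemistry: compounds 7 to 13 carry a stereocentre at the tertiary carbinol carbon and are made as racemates (9 and 11 as diastereomer mixtures). This carbon stops being a stereocentre once the ring alkene is saturated, so the achiral target needs no stereocontrol.

**Route**

Step 1
Reactants: 1 methyl 3-(benzyloxy)propanoate
Product: 2 Weinreb amide 3-(benzyloxy)-N-methoxy-N-methylpropanamide
Conditions: MeNH(OMe)·HCl (1.5 equiv), iPrMgCl (3 equiv), THF, −20 to 0 °C
Reagents that add atoms: N,O-dimethylhydroxylamine hydrochloride, CNOC.Cl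
Why: The chloromagnesium amide made in the flask from the hydroxylamine salt and iPrMgCl attacks the methyl ester to give the N-methoxy-N-methylamide (ester aminolysis, Weinreb amide formation), at a temperature low enough that beta-elimination of benzyl alcohol should not compete.

Step 2
Reactants: 3 bromoacetal 2-(2-bromoethyl)-1,3-dioxolane; 2 Weinreb amide 3-(benzyloxy)-N-methoxy-N-methylpropanamide
Product: 5 ketone 1-(benzyloxy)-5-(1,3-dioxolan-2-yl)pentan-3-one, via [2-(1,3-dioxolan-2-yl)ethyl]magnesium bromide 4 (not isolated)
Conditions: 3, Mg turnings, THF, 25–30 °C; then 2, THF, 0 °C to rt; aq. NH4Cl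
Reagents that add atoms: none
Why: Magnesium inserts into the primary C–Br bond below 30 °C, where the acetal Grignard reagent is stable, and its addition to the Weinreb amide stops at the chelated tetrahedral adduct, which releases the ketone only on aqueous work-up (Weinreb ketone synthesis).

Step 3
Reactants: 5 ketone 1-(benzyloxy)-5-(1,3-dioxolan-2-yl)pentan-3-one; 6 vinylmagnesium bromide
Product: 7 tertiary alcohol 1-(benzyloxy)-3-[2-(1,3-dioxolan-2-yl)ethyl]pent-4-en-3-ol (racemic)
Conditions: vinylMgBr (1.5 equiv), THF, −78 to 0 °C; aq. NH4Cl
Reagents that add atoms: none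
Why: 1,2-Addition of the vinyl Grignard reagent to the unhindered dialkyl ketone at low temperature should outrun enolisation and gives the tertiary allylic alcohol (Grignard addition); the carbinol stereocentre forms without control as a racemate, which does not matter, and the acetal and benzyl ether are inert.

Step 4
Reactants: 7 tertiary alcohol 1-(benzyloxy)-3-[2-(1,3-dioxolan-2-yl)ethyl]pent-4-en-3-ol
Product: 9 lactol 5-[2-(benzyloxy)ethyl]-5-ethenyloxolan-2-ol, via 6-(benzyloxy)-4-ethenyl-4-hydroxyhexanal 8 (not isolated)
Conditions: 1 M aq. HCl, THF, rt
Reagents that add atoms: water, O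
Why: Acid-catalysed hydrolysis of the dioxolane frees the aldehyde, which is trapped by the gamma tertiary hydroxyl as the five-membered cyclic hemiacetal (acetal hydrolysis and lactol formation); dilute acid at room temperature should leave the tertiary allylic alcohol un-ionised, and the lactol carbon forms as a mixture of epimers that does not matter.

Step 5
Reactants: 9 lactol 5-[2-(benzyloxy)ethyl]-5-ethenyloxolan-2-ol; 6 vinylmagnesium bromide
Product: 11 diol 8-(benzyloxy)-6-ethenyloct-1-ene-3,6-diol, via bromomagnesium 1-(benzyloxy)-3-ethenyl-6-oxohexan-3-olate 10 (not isolated)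
Conditions: vinylMgBr (3 equiv), THF, 0 °C to rt; aq. NH4Cl
Reagents that add atoms: none
Why: One equivalent of the Grignard reagent deprotonates the lactol, whose magnesium salt opens to the tertiary bromomagnesium alkoxide 10 bearing a free aldehyde, and a second equivalent adds to that aldehyde (Grignard addition to a lactol), giving after work-up the 1,4-diol as a diastereomer mixture that converges to one ketone in the next step.

Step 6
Reactants: 11 diol 8-(benzyloxy)-6-ethenyloct-1-ene-3,6-diol
Product: 12 dienone 8-(benzyloxy)-6-ethenyl-6-hydroxyoct-1-en-3-one (racemic)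
Conditions: activated MnO2 (excess), CH2Cl2, rt; filtered and used without delay
Reagents that add atoms: none
Why: Activated MnO2 oxidises the secondary allylic alcohol to the vinyl ketone (allylic alcohol oxidation on MnO2), while the tertiary allylic alcohol has no carbinol hydrogen and, with no chromium oxidant present, cannot undergo oxidative transposition; the benzyl ether and both alkenes are untouched.

Step 7
Reactants: 12 dienone 8-(benzyloxy)-6-ethenyl-6-hydroxyoct-1-en-3-one
Product: 13 cyclohexenone 4-[2-(benzyloxy)ethyl]-4-hydroxycyclohex-2-en-1-one (racemic)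
Conditions: second-generation Grubbs catalyst (H2IMes)(PCy3)Cl2Ru=CHPh (5 mol%), CH2Cl2 (0.005 M), 40 °C
Reagents that add atoms: none
Why: The ruthenium benzylidene should first exchange onto the electron-richer vinyl group of the tertiary carbinol by [2+2] cycloaddition and cycloreversion, and the resulting alkylidene then adds intramolecularly across the vinyl ketone C=C to a ruthenacyclobutane whose cycloreversion releases the enone and a ruthenium methylidene. The closest known reaction type is ring-closing metathesis of a terminal alkene onto an acrylate or vinyl ketone, which is established for free allylic alcohols and gives cyclic alpha,beta-unsaturated carbonyl compounds. The single ring closes as a six-membered carbocycle by forming C2=C3, because four atoms separate the two alkenes (a 1,7-diene) and no other ring size is accessible; loss of ethene makes the closure irreversible. No stereocentre is created, and the racemic carbinol carbon is carried through unchanged. The selectivity needed is ring closure over intermolecular cross-metathesis, which is secured by high dilution, by the quaternary carbinol carbon that folds the chain toward cyclisation, and by the reluctance of the electron-poor vinyl ketone to homodimerise.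

Step 8
Reactants: 13 cyclohexenone 4-[2-(benzyloxy)ethyl]-4-hydroxycyclohex-2-en-1-one
Product: 15 keto diol 4-hydroxy-4-(2-hydroxyethyl)cyclohexan-1-one, via 4-[2-(benzyloxy)ethyl]-4-hydroxycyclohexan-1-one 14 (not isolated)
Conditions: H2 (1 atm), Pd/C (10% Pd), EtOAc, rt
Reagents that add atoms: none
Why: Palladium-catalysed hydrogenation saturates the enone C=C first, which removes the only stereocentre and forestalls conjugate addition of the side-chain oxygen, and then cleaves the benzyl ether by hydrogenolysis (catalytic hydrogenation and O-debenzylation), while the ketone and the now non-allylic tertiary alcohol should be stable in ethyl acetate.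

Step 9
Reactants: 15 keto diol 4-hydroxy-4-(2-hydroxyethyl)cyclohexan-1-one; 16 palmitoyl chloride (hexadecanoyl chloride)
Product: 17 2-(1-hydroxy-4-oxocyclohexyl)ethyl hexadecanoate
Conditions: 16 (1.05 equiv), Et3N, CH2Cl2, 0 °C
Reagents that add atoms: none
Why: With about one equivalent of the acid chloride at 0 °C, the unhindered primary alcohol is acylated far faster than the tertiary cyclohexanol (esterification with an acyl chloride and amine base), and the ketone is inert.

**Compound list**

1 | methyl 3-(benzyloxy)propanoate | COC(=O)CCOCc1ccccc1 | starting material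
2 | 3-(benzyloxy)-N-methoxy-N-methylpropanamide | CON(C)C(=O)CCOCc1ccccc1 | intermediate
3 | 2-(2-bromoethyl)-1,3-dioxolane | BrCCC1OCCO1 | starting material
4 | [2-(1,3-dioxolan-2-yl)ethyl]magnesium bromide | Br[Mg]CCC1OCCO1 | intermediate
5 | 1-(benzyloxy)-5-(1,3-dioxolan-2-yl)pentan-3-one | O=C(CCOCc1ccccc1)CCC1OCCO1 | intermediate
6 | vinylmagnesium bromide | C=C[Mg]Br | starting material
7 | 1-(benzyloxy)-3-[2-(1,3-dioxolan-2-yl)ethyl]pent-4-en-3-ol | C=CC(O)(CCOCc1ccccc1)CCC1OCCO1 | intermediate
8 | 6-(benzyloxy)-4-ethenyl-4-hydroxyhexanal | O=CCCC(O)(C=C)CCOCc1ccccc1 | intermediate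
9 | 5-[2-(benzyloxy)ethyl]-5-ethenyloxolan-2-ol | OC1CCC(C=C)(CCOCc2ccccc2)O1 | intermediate
10 | bromomagnesium 1-(benzyloxy)-3-ethenyl-6-oxohexan-3-olate | C=CC(O[Mg]Br)(CCOCc1ccccc1)CCC=O | intermediate
11 | 8-(benzyloxy)-6-ethenyloct-1-ene-3,6-diol | C=CC(O)CCC(O)(C=C)CCOCc1ccccc1 | intermediate
12 | 8-(benzyloxy)-6-ethenyl-6-hydroxyoct-1-en-3-one | C=CC(=O)CCC(O)(C=C)CCOCc1ccccc1 | intermediate
13 | 4-[2-(benzyloxy)ethyl]-4-hydroxycyclohex-2-en-1-one | O=C1C=CC(O)(CCOCc2ccccc2)CC1 | intermediate
14 | 4-[2-(benzyloxy)ethyl]-4-hydroxycyclohexan-1-one | O=C1CCC(O)(CCOCc2ccccc2)CC1 | intermediate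
15 | 4-hydroxy-4-(2-hydroxyethyl)cyclohexan-1-one | O=C1CCC(O)(CCO)CC1 | intermediate
16 | palmitoyl chloride | CCCCCCCCCCCCCCCC(=O)Cl | starting material
17 | 2-(1-hydroxy-4-oxocyclohexyl)ethyl hexadecanoate | CCCCCCCCCCCCCCCC(=O)OCCC1(O)CCC(=O)CC1 | target

**Step count**

Total steps: 9. Longest linear sequence: 9 steps (1 to 17).

**Steps most likely to fail**

Step 7 (ring-closing metathesis). The ruthenium carbene may be held back by the electron-poor vinyl ketone, so that ring closure becomes slow and intermolecular cross-metathesis or oligomerisation of the labile enone takes over. Fallback: set out from diol 11 and run the metathesis before the oxidation. With the same ruthenium catalyst in dilute CH2Cl2 at 40 °C, both alkenes are electron-rich allylic alcohols and should close to 1-[2-(benzyloxy)ethyl]cyclohex-2-ene-1,4-diol F1. MnO2 in CH2Cl2 then oxidises the secondary ring allylic alcohol, and the route is rejoined at compound 13.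

Step 6 (MnO2 oxidation). Oxidation of a vinyl carbinol that lacks further conjugation may stall on MnO2, and the vinyl ketone may be lost by polymerisation or conjugate addition during long contact times and concentration. Fallback: set out from lactol 9 and avoid the allylic oxidation altogether. The lactol is oxidised with TEMPO (cat.) and PhI(OAc)2 in CH2Cl2 to the lactone 5-[2-(benzyloxy)ethyl]-5-ethenyloxolan-2-one F2. The lactone is opened with MeNH(OMe)·HCl and AlMe3 in CH2Cl2 to the hydroxy Weinreb amide 6-(benzyloxy)-4-ethenyl-4-hydroxy-N-methoxy-N-methylhexanamide F3, which is used crude and at once so that it does not close back to the lactone. Treating it with excess vinylMgBr in THF at 0 °C and quenching inversely into cold aqueous NH4Cl should deliver the vinyl ketone directly, and the route is rejoined at compound 12.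

Step 4 (acetal hydrolysis). While the dioxolane is being cleaved, the acid may ionise the tertiary allylic alcohol, leading to allylic transposition or dehydration. Fallback: set out from ketone 5 and hydrolyse the acetal before any allylic alcohol is present. 1 M aq. HCl in THF should give the keto aldehyde 6-(benzyloxy)-4-oxohexanal F4. Excess vinylMgBr in THF from −78 to 0 °C (with anhydrous CeCl3 if enolisation interferes) then adds to both carbonyl groups, and the route is rejoined at compound 11.

**Further compounds**

F1 | step 7 | 1-[2-(benzyloxy)ethyl]cyclohex-2-ene-1,4-diol | OC1C=CC(O)(CCOCc2ccccc2)CC1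
F2 | step 6 | 5-[2-(benzyloxy)ethyl]-5-ethenyloxolan-2-one | O=C1CCC(C=C)(CCOCc2ccccc2)O1
F3 | step 6 | 6-(benzyloxy)-4-ethenyl-4-hydroxy-N-methoxy-N-methylhexanamide | CON(C)C(=O)CCC(O)(C=C)CCOCc1ccccc1
F4 | step 4 | 6-(benzyloxy)-4-oxohexanal | O=CCCC(=O)CCOCc1ccccc1
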